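Numbering (chamigrene): ring B = C1–C6 (C6 spiro, C2 Cl, C3 Me/Br); ring A = C6–C11 (C7 Me, C7=C8, C9 H2, C10 Br, C11 Me2). Target = (2S,3S,6S,10R)-3,10-dibromo-2-chloro-α-chamigrene.
Feature used: inside ring A the C10–Br carbon is homoallylic to C7=C8 (a cyclohex-3-enyl bromide). This is the opened form of a bicyclo[3.1.0]hex-2-yl (cyclopropylcarbinyl) cation that carries an extra C8–C10 bond.
Cuts, in retrosynthetic order: C3–Br (back to C3–OH); C10–Br with re-closure of C8–C10 (ring A back to a cyclopentane fused to a cyclopropane, C7 carbinol); C7–CH3; C2–Cl/C3–O; C3–CH3; C1=C2 (aldol) and C5–C6 (Michael); C6–CHO; C8–C9/C8–C10 (carbenoid); C6–C11 (Grignard).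
Forward: the five-membered ring and the cyclopropane arise together (step 2). Ring B is spiro-annulated on C6 (steps 4–6) and functionalised (steps 7–9). Ring A reaches its final size last, by one-carbon ring expansion (step 11).
Stereochemistry: (S)-epichlorohydrin fixes the cyclopropane (C8, C10); the cyclopropane face directs the Michael addition (C6); axial C7 on ring B directs Cl+ (C2, C3, anti addition). Inversion at C10 in the ring expansion and retention at C3 in the last step carry this into the target.

Key step: step 11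

Assumption: 16 is drawn as the C7 epimer expected from attack anti to the cyclopropane, and either epimer gives the same cation 17; 8 is drawn as its chelated enol.

Step 1
Reactants: 1 (S)-epichlorohydrin; 2 prenyl chloride (1-chloro-3-methylbut-2-ene)
Product: 4 (S)-1-chloro-4,4-dimethylhex-5-en-2-ol, via prenylmagnesium chloride 3 (not isolated)
Conditions: Mg, THF, 0 °C; then 1, −30 → 0 °C; H2O
Reagents that add atoms: none
Why: Allylic Grignard reagents attack terminal epoxides through their γ-carbon (SE2′ epoxide opening), which makes the C6–C11 bond and the gem-dimethyl carbon at once while the stereocentre of 1 is not touched.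

Step 2
Reactants: 4 (S)-1-chloro-4,4-dimethylhex-5-en-2-ol
Product: 6 (1S,2S,5R)-4,4-dimethylbicyclo[3.1.0]hexan-2-ol, via (S)-2-(2,2-dimethylbut-3-enyl)oxirane 5 (not isolated)
Conditions: lithium 2,2,6,6-tetramethylpiperidide (LiTMP, 3 equiv), t-BuOMe, −78 → 0 °C; H2O
Reagents that add atoms: none
Why: The base closes 4 to epoxide 5 and lithiates its CH2 trans to the chain, and the α-lithiated epoxide then cyclopropanates the tethered vinyl group as a carbenoid (intramolecular cyclopropanation of an unsaturated terminal epoxide), so C8 and C10 are set by the epoxide stereocentre with the oxygen trans to the cyclopropane CH2.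

Step 3
Reactants: 6 (1S,2S,5R)-4,4-dimethylbicyclo[3.1.0]hexan-2-ol
Product: 7 (1S,5R)-4,4-dimethylbicyclo[3.1.0]hexan-2-one
Conditions: TEMPO (cat.), KBr (cat.), NaOCl, NaHCO3, CH2Cl2/H2O, 0 °C
Reagents that add atoms: none
Why: Anelli oxidation of a secondary alcohol, to which the cyclopropane and its two stereocentres are inert.

Step 4
Reactants: 7 (1S,5R)-4,4-dimethylbicyclo[3.1.0]hexan-2-one
Product: 8 (1S,5R,Z)-3-(hydroxymethylidene)-4,4-dimethylbicyclo[3.1.0]hexan-2-one
Conditions: NaH, HCO2Et, THF, 0 °C → rt; then 1 M HCl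
Reagents that add atoms: ethyl formate, CCOC=O
Why: Crossed Claisen condensation (formylation) at C6, the only enolisable position because C8 is a cyclopropane bridgehead; the new carbon is C1.

Step 5
Reactants: 8 (1S,5R,Z)-3-(hydroxymethylidene)-4,4-dimethylbicyclo[3.1.0]hexan-2-one; 9 methyl vinyl ketone
Product: 10 (1S,3S,5R)-4,4-dimethyl-2-oxo-3-(3-oxobutyl)bicyclo[3.1.0]hexane-3-carbaldehyde
Conditions: Et3N (0.2 equiv), CH2Cl2, 0 °C → rt
Reagents that add atoms: none
Why: Amine-catalysed Michael addition of a β-keto aldehyde, in which the enone should approach the flat enol on the face away from the cyclopropane CH2 (C9), placing C5 anti and the formyl carbon C1 syn to C9 and so setting C6.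

Step 6
Reactants: 10 (1S,3S,5R)-4,4-dimethyl-2-oxo-3-(3-oxobutyl)bicyclo[3.1.0]hexane-3-carbaldehyde
Product: 11 (1S,3R,5R)-4,4-dimethylspiro[bicyclo[3.1.0]hexane-3,1'-cyclohex-2'-ene]-2,4'-dione
Conditions: piperidine (0.3 equiv), AcOH (0.3 equiv), toluene, 80 °C, −H2O
Reagents that add atoms: none
Why: Intramolecular aldol condensation (second half of a Robinson-type spiroannulation), in which only the side-chain methyl carbon reaches the non-enolisable aldehyde through a six-membered ring and the buffered amine salt avoids retro-Claisen loss of the formyl group.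

Step 7
Reactants: 11 (1S,3R,5R)-4,4-dimethylspiro[bicyclo[3.1.0]hexane-3,1'-cyclohex-2'-ene]-2,4'-dione
Product: 13 (1S,3R,5R)-4,4-dimethyl-2-oxospiro[bicyclo[3.1.0]hexane-3,1'-cyclohex-3'-en]-4'-yl trifluoromethanesulfonate, via lithium enolate 12 (not isolated)
Conditions: LiBH(s-Bu)3 (L-Selectride, 1.05 equiv), THF, −78 °C; then PhNTf2, −78 → 0 °C
Reagents that add atoms: N-phenylbis(trifluoromethanesulfonimide), O=S(=O)(N(c1ccccc1)S(=O)(=O)C(F)(F)F)C(F)(F)F
Why: Conjugate hydride reduction gives the enolate regiospecifically on the C2 side and O-triflation freezes it, so the two arms of ring B (and with them C6) stay distinct while the congested C7 ketone should be left alone.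

Step 8
Reactants: 13 (1S,3R,5R)-4,4-dimethyl-2-oxospiro[bicyclo[3.1.0]hexane-3,1'-cyclohex-3'-en]-4'-yl trifluoromethanesulfonate
Product: 14 (1S,3R,5R)-4,4,4'-trimethylspiro[bicyclo[3.1.0]hexane-3,1'-cyclohex-3'-en]-2-one
Conditions: MeMgBr (1.3 equiv), Fe(acac)3 (5 mol %), THF/NMP, −30 °C
Reagents that add atoms: methylmagnesium bromide, C[Mg]Br
Why: Iron-catalysed Kumada-type cross-coupling of an enol triflate is faster than addition to the hindered, non-enolisable C7 ketone and installs the C3 methyl group.

Step 9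
Reactants: 14 (1S,3R,5R)-4,4,4'-trimethylspiro[bicyclo[3.1.0]hexane-3,1'-cyclohex-3'-en]-2-one
Product: 15 (1S,3R,3'S,4'S,5R)-3'-chloro-4'-hydroxy-4,4,4'-trimethylspiro[bicyclo[3.1.0]hexane-3,1'-cyclohexan]-2-one
Conditions: trichloroisocyanuric acid (0.35 equiv), acetone/H2O, 0 °C
Reagents that add atoms: trichloroisocyanuric acid, O=C1N(Cl)C(=O)N(Cl)C(=O)N1Cl; water, O
Why: Chlorohydrin formation (anti, Markovnikov addition): with C11 equatorial and the acyl carbon C7 axial on ring B, Cl+ should add irreversibly to the face opposite C7 and water then opens at tertiary C3 from the other face, which sets C2 and C3 relative to C6.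

Step 10
Reactants: 15 (1S,3R,3'S,4'S,5R)-3'-chloro-4'-hydroxy-4,4,4'-trimethylspiro[bicyclo[3.1.0]hexane-3,1'-cyclohexan]-2-one
Product: 16 (1S,2S,3R,3'S,4'S,5R)-3'-chloro-2,4,4,4'-tetramethylspiro[bicyclo[3.1.0]hexane-3,1'-cyclohexane]-2,4'-diol
Conditions: MeLi (3 equiv), Et2O, −78 → −40 °C; H2O
Reagents that add atoms: methyllithium, [Li]C
Why: 1,2-Addition of MeLi to a ketone that cannot enolise (quaternary C6, bridgehead C8), expected anti to the cyclopropane although the C7 configuration is lost in step 11, while the C3 lithium alkoxide cannot displace the gauche chloride at low temperature.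

Step 11
Reactants: 16 (1S,2S,3R,3'S,4'S,5R)-3'-chloro-2,4,4,4'-tetramethylspiro[bicyclo[3.1.0]hexane-3,1'-cyclohexane]-2,4'-diol
Product: 18 (2S,3S,6S,10R)-10-bromo-2-chloro-α-chamigren-3-ol, via cyclopropylcarbinyl cation 17 (not isolated)
Conditions: MgBr2·OEt2 (3 equiv), Et2O, 0 °C → reflux
Reagents that add atoms: magnesium bromide, [Mg+2].[Br-].[Br-]
Why: MgBr2 ionises the tertiary C7–OH to the cyclopropylcarbinyl (bicyclo[3.1.0]hex-2-yl) cation 17, whose charge is shared with C10 and C9, and bromide opens it at C10 with cleavage of the inner C8–C10 bond, so that the five-membered ring C6–C7–C8–C10–C11 takes up C9 and becomes six-membered ring A with C7=C8 and C10–Br in place. The closest known reaction types are the Julia cyclopropyl carbinol to homoallyl bromide rearrangement and its ring-enlarging forms, namely the retro-i-steroid opening that gives 3β-halo-Δ5-steroids, the acid opening of sabinene hydrate to terpinen-4-ol and the conversion of bicyclo[3.1.0]hexan-2-ols into cyclohex-3-enyl derivatives. No ring-closing bond is formed: ring A is the periphery of the bicycle and is set free by breaking the zero-atom bridge. C10 is the only new stereocentre and is fixed by backside attack of bromide anti to the departing C8 (inversion at the cyclopropane carbon), so its configuration comes from the cyclopropane made in step 2, while C2, C3 and C6 are not involved and the C7 stereocentre disappears. The step needs inner-bond (C8–C10) over outer-bond (C8–C9) cleavage, which is secured by better charge stabilisation at secondary C10 than at primary C9, by the boat-shaped bicycle that brings the cation close to the bisected geometry, by the larger strain release and by the reversibility of bromide capture at tertiary C7. It also needs chemoselectivity over the C3 alcohol, which the β-chlorine deactivates towards ionisation under these mild conditions.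

Step 12
Reactants: 18 (2S,3S,6S,10R)-10-bromo-2-chloro-α-chamigren-3-ol
Product: 19 (2S,3S,6S,10R)-3,10-dibromo-2-chloro-α-chamigrene
Conditions: Me3SiBr (2.5 equiv), CH2Cl2, −20 → 0 °C
Reagents that add atoms: bromotrimethylsilane, C[Si](C)(C)Br
Why: Substitution of a tertiary alcohol by Me3SiBr in a trans-halohydrin (neighbouring-group substitution): the face of the β-chloro cation opposite the leaving oxygen is held by the C2 chlorine and the bromide counter-ion sits where the oxygen left, so retention at C3 and Br trans to Cl are expected.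

Compound list
1 | (S)-epichlorohydrin | ClC[C@@H]1CO1 | starting material
2 | prenyl chloride (1-chloro-3-methylbut-2-ene) | CC(C)=CCCl | starting material
3 | prenylmagnesium chloride | CC(C)=CC[Mg]Cl | intermediate
4 | (S)-1-chloro-4,4-dimethylhex-5-en-2-ol | ClC[C@@H](O)CC(C)(C)C=C | intermediate
5 | (S)-2-(2,2-dimethylbut-3-enyl)oxirane | C=CC(C)(C)C[C@H]1CO1 | intermediate
6 | (1S,2S,5R)-4,4-dimethylbicyclo[3.1.0]hexan-2-ol (OH trans to the cyclopropane CH2) | O[C@@H]1[C@H]2C[C@H]2C(C)(C)C1 | intermediate
7 | (1S,5R)-4,4-dimethylbicyclo[3.1.0]hexan-2-one | O=C1[C@H]2C[C@H]2C(C)(C)C1 | intermediate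
8 | (1S,5R,Z)-3-(hydroxymethylidene)-4,4-dimethylbicyclo[3.1.0]hexan-2-one | O=C1[C@H]2C[C@H]2C(C)(C)/C1=C/O | intermediate
9 | methyl vinyl ketone | C=CC(C)=O | starting material
10 | (1S,3S,5R)-4,4-dimethyl-2-oxo-3-(3-oxobutyl)bicyclo[3.1.0]hexane-3-carbaldehyde (CHO syn to the cyclopropane CH2) | O=C1[C@H]2C[C@H]2C(C)(C)[C@]1(C=O)CCC(C)=O | intermediate
11 | (1S,3R,5R)-4,4-dimethylspiro[bicyclo[3.1.0]hexane-3,1'-cyclohex-2'-ene]-2,4'-dione | O=C1[C@H]2C[C@H]2C(C)(C)[C@]13CCC(=O)C=C3 | intermediate
12 | lithium enolate of the 1,4-reduced enone (C2=C3–OLi) | O=C1[C@H]2C[C@H]2C(C)(C)[C@]13CCC(O[Li])=CC3 | intermediate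
13 | (1S,3R,5R)-4,4-dimethyl-2-oxospiro[bicyclo[3.1.0]hexane-3,1'-cyclohex-3'-en]-4'-yl trifluoromethanesulfonate | O=C1[C@H]2C[C@H]2C(C)(C)[C@]13CCC(OS(=O)(=O)C(F)(F)F)=CC3 | intermediate
14 | (1S,3R,5R)-4,4,4'-trimethylspiro[bicyclo[3.1.0]hexane-3,1'-cyclohex-3'-en]-2-one | O=C1[C@H]2C[C@H]2C(C)(C)[C@]13CCC(C)=CC3 | intermediate
15 | (1S,3R,3'S,4'S,5R)-3'-chloro-4'-hydroxy-4,4,4'-trimethylspiro[bicyclo[3.1.0]hexane-3,1'-cyclohexan]-2-one | O=C1[C@H]2C[C@H]2C(C)(C)[C@]13CC[C@](C)(O)[C@@H](Cl)C3 | intermediate
16 | (1S,2S,3R,3'S,4'S,5R)-3'-chloro-2,4,4,4'-tetramethylspiro[bicyclo[3.1.0]hexane-3,1'-cyclohexane]-2,4'-diol | C[C@]1(O)[C@H]2C[C@H]2C(C)(C)[C@]13CC[C@](C)(O)[C@@H](Cl)C3 | intermediate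
17 | tertiary cyclopropylcarbinyl cation at C7 | C[C+]1[C@H]2C[C@H]2C(C)(C)[C@]13CC[C@](C)(O)[C@@H](Cl)C3 | intermediate
18 | (2S,3S,6S,10R)-10-bromo-2-chloro-α-chamigren-3-ol | CC1=CC[C@@H](Br)C(C)(C)[C@]12CC[C@](C)(O)[C@@H](Cl)C2 | intermediate
19 | (2S,3S,6S,10R)-3,10-dibromo-2-chloro-α-chamigrene | CC1=CC[C@@H](Br)C(C)(C)[C@]12CC[C@](C)(Br)[C@@H](Cl)C2 | target

Total step count: 12. Longest linear sequence: 12 steps (1 and 2 to 19).

Steps most likely to fail

Step 11. Bromide may attack the unhindered cyclopropane CH2 (C9) with cleavage of the outer C8–C9 bond, or the cation may lose a proton from the C7 methyl group. The fallback sets out from 16 and comes back at 18. It separates the choice of bond from the C–Br bond formation.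
- Equilibrating acid-catalysed hydration (HClO4 cat., aqueous dioxane, warm) should turn 16 into the ring-enlarged homoallylic alcohol (2S,3S,6S,10R)-2-chloro-α-chamigrene-3,10-diol F1. This is the thermodynamic outcome known for bicyclo[3.1.0]hexan-2-ols.
- The secondary hydroxyl is mesylated (MsCl, Et3N, CH2Cl2) to the C10 methanesulfonate F2.
- LiBr in acetone replaces the mesylate with retention through homoallylic participation of C7=C8 (cholesteryl-type substitution), giving 18.

Step 12. The open β-chloro cation may lose a proton, may be captured from the axial side with loss of the C3 configuration, or HBr may add to C7=C8. The fallback sets out from 14 and comes back at 19. It puts bromine on ring B as the bridging group instead of chlorine.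
- MeLi converts 14 into the carbinol (1S,2S,3R,5R)-2,4,4,4'-tetramethylspiro[bicyclo[3.1.0]hexane-3,1'-cyclohex-3'-en]-2-ol F3.
- MgBr2·OEt2 ring-expands F3 to (6S,10R)-10-bromo-α-chamigrene F4.
- m-CPBA epoxidises the less hindered ring-B alkene to (2S,3R,6S,10R)-10-bromo-2,3-epoxy-α-chamigrene F5 (oxygen on the face of C11).
- LiBr/AcOH opens the epoxide at C2 (trans-diaxial opening) to (2R,3R,6S,10R)-2,10-dibromo-α-chamigren-3-ol F6.
- Dry HCl with ZnCl2 (cat.) replaces the tertiary hydroxyl through the bromonium ion, giving (2R,3R,6S,10R)-2,10-dibromo-3-chloro-α-chamigrene F7 beside 19.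
- Warming in MeCN should move F7 to 19 by the diaxial-to-diequatorial rearrangement of vicinal dihalides, in which each halogen shifts on its own face.

Step 5. Bond formation beside the gem-dimethyl carbon may be slow, the formyl group may be lost by retro-Claisen cleavage, and the facial bias of the remote cyclopropane may be too small. The fallback sets out from 7 and comes back at 14, with catalyst control at C6.
- LDA and 4-iodo-2-methylbut-1-ene give (1S,3S,5R)-4,4-dimethyl-3-(3-methylbut-3-enyl)bicyclo[3.1.0]hexan-2-one F8.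
- KHMDS and allyl chloroformate give allyl (1S,5R)-4,4-dimethyl-3-(3-methylbut-3-enyl)bicyclo[3.1.0]hex-2-en-2-yl carbonate F9.
- Pd2(dba)3 with the enantiomer of t-BuPHOX that places allyl syn to C9 effects a decarboxylative asymmetric allylation (Tsuji type) to (1S,3R,5R)-3-allyl-4,4-dimethyl-3-(3-methylbut-3-enyl)bicyclo[3.1.0]hexan-2-one F10.
- Ring-closing metathesis with second-generation Grubbs catalyst closes C2=C3 and gives 14.

Further compounds
F1 | step 11 | (2S,3S,6S,10R)-2-chloro-α-chamigrene-3,10-diol | CC1=CC[C@@H](O)C(C)(C)[C@]12CC[C@](C)(O)[C@@H](Cl)C2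
F2 | step 11 | (2S,3S,6S,10R)-2-chloro-3-hydroxy-α-chamigren-10-yl methanesulfonate | CC1=CC[C@@H](OS(C)(=O)=O)C(C)(C)[C@]12CC[C@](C)(O)[C@@H](Cl)C2
F3 | step 12 | (1S,2S,3R,5R)-2,4,4,4'-tetramethylspiro[bicyclo[3.1.0]hexane-3,1'-cyclohex-3'-en]-2-ol | C[C@]1(O)[C@H]2C[C@H]2C(C)(C)[C@]13CCC(C)=CC3
F4 | step 12 | (6S,10R)-10-bromo-α-chamigrene | CC1=CC[C@@H](Br)C(C)(C)[C@]12CCC(C)=CC2
F5 | step 12 | (2S,3R,6S,10R)-10-bromo-2,3-epoxy-α-chamigrene | CC1=CC[C@@H](Br)C(C)(C)[C@]12CC[C@@]3(C)O[C@H]3C2
F6 | step 12 | (2R,3R,6S,10R)-2,10-dibromo-α-chamigren-3-ol | CC1=CC[C@@H](Br)C(C)(C)[C@]12CC[C@@](C)(O)[C@H](Br)C2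
F7 | step 12 | (2R,3R,6S,10R)-2,10-dibromo-3-chloro-α-chamigrene | CC1=CC[C@@H](Br)C(C)(C)[C@]12CC[C@@](C)(Cl)[C@H](Br)C2
F8 | step 5 | (1S,3S,5R)-4,4-dimethyl-3-(3-methylbut-3-enyl)bicyclo[3.1.0]hexan-2-one | O=C1[C@H]2C[C@H]2C(C)(C)[C@@H]1CCC(C)=C
F9 | step 5 | allyl (1S,5R)-4,4-dimethyl-3-(3-methylbut-3-enyl)bicyclo[3.1.0]hex-2-en-2-yl carbonate | C=CCOC(=O)OC1=C(CCC(C)=C)C(C)(C)[C@@H]2C[C@H]12
F10 | step 5 | (1S,3R,5R)-3-allyl-4,4-dimethyl-3-(3-methylbut-3-enyl)bicyclo[3.1.0]hexan-2-one | O=C1[C@H]2C[C@H]2C(C)(C)[C@]1(CC=C)CCC(C)=C
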